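**Retrosynthetic overview**

1. Target ⇐ 15-hydroxy acid (acetylation) ⇐ 15-O-silyl acid (desilylation); the skeleton is complete after the key step.
2. Key disconnection C9–C10, opening ring B (C5–C6–C7–C8–C9–C10). Enabling feature: the C19 carboxyl on C4 and the C20 methyl on C10 are 1,3-diaxial on the β-face of ring A (C1–C5, C10), so C19 can be tied to C10 as a temporary γ-lactone (ring C4–C19–O–C10–C5) that already carries C20. Catalytic TMSOTf ionises its C10–O bond and a C17-silylated allylsilane (retron: the C8=C17 methylene next to C9) closes ring B with inversion at C10 and frees the acid.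
3. C6–C7: alkylation of a C6 sulfone on ring A with an allylic bromide made from geranyl acetate (alkyne homologation, then Cu-catalysed anti-carbomagnesiation, which fixes the C8=C9 geometry and brings in C17–Si), then desulfonylation.
4. Ring A is bought as a cyclohexenone: asymmetric conjugate methylation sets C4, formaldehyde aldol/lactonisation sets C5 through a first temporary 19,6-lactone, which is switched (methylenation, thiolate opening, acid lactonisation) to the 19,10-lactone.
5. Order of rings: ring A (present from the start) → temporary lactone rings (both cleaved again) → ring B last.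

Key step: step 14

Remark: labdane numbering (C1–C20) is used for all intermediates, α/β refer to the usual orientation with C20 β, and compounds 1 and 9 and all named reagents are taken as commercial.

**Route**

Step 1
Reactants: 1 methyl 3-oxocyclohex-1-ene-1-carboxylate
Product: 4 cis-fused keto-lactone (19,6-olide, C10 ketone, C4 quaternary), via methylzinc enolate 2 (not isolated), via hydroxymethyl ketone 3 (not isolated)
Conditions: Me2Zn, (CuOTf)2·C6H6 (cat.), chiral NHC–Ag complex (cat.), t-BuOMe, −30 °C; CH2O (THF), −78 → −30 °C; aq NH4Cl; then TsOH·H2O (cat.), PhMe, 60 °C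
Reagents that add atoms: dimethylzinc C[Zn]C; formaldehyde C=O
Why: Copper–NHC-catalysed asymmetric conjugate addition of Me2Zn to the β-carboxy enone should build the C4 quaternary centre (face chosen by the chiral ligand) and give a regiodefined zinc enolate that adds to formaldehyde at C5 (aldol), and under TsOH only the C5 epimer with CH2OH cis to the C19 ester can close the γ-lactone while C5, α to the C10 ketone, equilibrates, so the cis-fused lactone is the sink that fixes C5 relative to C4.

Step 2
Reactants: 4 cis-fused keto-lactone
Product: 5 methylene lactone (19,6-olide with C10=C20H2)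
Conditions: Zn, CH2Br2, TiCl4, THF/CH2Cl2, 0 °C → rt
Reagents that add atoms: dibromomethane BrCBr
Why: Takai–Lombardo methylenation with the non-basic gem-dizinc/titanium reagent should convert the hindered, enolisable C10 ketone into the exocyclic methylene without β-elimination of the acyloxy group, epimerisation at C5 or attack on the lactone, and no stereocentre is formed.

Step 3
Reactants: 5 methylene lactone
Product: 6 thioether acid (C6–SPh, free C19 acid, C10=C20H2)
Conditions: PhSNa, DMF, 100 °C; then 1 M HCl
Reagents that add atoms: sodium benzenethiolate [Na+].[S-]c1ccccc1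
Why: The soft thiolate should open the γ-lactone by SN2 attack at the primary C6–O carbon (alkyl–oxygen cleavage), which frees the C19 carboxylate and puts the sulfur handle on C6 without touching C4 or C5.

Step 4
Reactants: 6 thioether acid
Product: 7 bridged lactone sulfide (19,10-olide, C20 now a methyl group)
Conditions: TfOH (10 mol%), CH2Cl2, 0 °C
Reagents that add atoms: none
Why: Brønsted acid-catalysed Markovnikov lactonisation of a γ,δ-unsaturated acid: protonation at C20 gives the tertiary C10 cation, which the C19 carboxyl can reach only across the β-face (1,3-diaxial bridge), so the new C10 centre (O β-axial, CH3 equatorial) is set by the ring constraint.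

Step 5
Reactants: 7 bridged lactone sulfide
Product: 8 bridged lactone sulfone (C6–SO2Ph)
Conditions: 30% H2O2, (NH4)6Mo7O24 (cat.), EtOH, 0 °C → rt
Reagents that add atoms: hydrogen peroxide OO
Why: Molybdate-catalysed peroxide oxidation should take the sulfide to the sulfone chemoselectively, since no alkene is left in the molecule, and provides the carbanion-stabilising group for the C6–C7 bond.

Step 6
Reactants: 9 geranyl acetate
Product: 11 (E)-6-acetoxy-4-methylhex-4-enal, via secondary ozonide 10 (not isolated)
Conditions: O3 (1 equiv), CH2Cl2, pyridine, −78 °C; Me2S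
Reagents that add atoms: ozone [O-][O+]=O
Why: Ozonolysis with one equivalent of ozone should cleave the electron-rich 6,7-alkene in preference to the 2,3-alkene deactivated by the allylic acetate, and Me2S reduces the ozonide to the aldehyde with the (E)-alkene untouched.

Step 7
Reactants: 11 (E)-6-acetoxy-4-methylhex-4-enal
Product: 12 (E)-3-methylhept-2-en-6-yn-1-ol
Conditions: dimethyl (1-diazo-2-oxopropyl)phosphonate, K2CO3, MeOH, 0 °C → rt
Reagents that add atoms: Bestmann–Ohira reagent COP(=O)(OC)C(=[N+]=[N-])C(C)=O
Why: Seyferth–Gilbert homologation with the Bestmann–Ohira reagent should turn the aldehyde into the terminal alkyne (the new carbon is C8), and the K2CO3/MeOH medium removes the acetate by transesterification in the same operation.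

Step 8
Reactants: 12 (E)-3-methylhept-2-en-6-yn-1-ol
Product: 13 TBS ether of 12
Conditions: TBSCl, imidazole, DMF, rt
Reagents that add atoms: tert-butyldimethylsilyl chloride CC(C)(C)[Si](C)(C)Cl
Why: Standard silylation of the primary allylic alcohol gives an ether that should survive BuLi, the Grignard reagent, LDA, SmI2 and TMSOTf.

Step 9
Reactants: 13 TBS ether of 12
Product: 15 (E)-8-[(tert-butyldimethylsilyl)oxy]-6-methyloct-6-en-2-yn-1-ol, via lithium acetylide 14 (not isolated)
Conditions: n-BuLi, THF, −78 °C; (CH2O)n, → rt; aq NH4Cl
Reagents that add atoms: formaldehyde (from paraformaldehyde) C=O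
Why: Deprotonation of the terminal alkyne and addition of the acetylide to formaldehyde adds C7 as the propargylic alcohol that directs the next step.

Step 10
Reactants: 15 (E)-8-[(tert-butyldimethylsilyl)oxy]-6-methyloct-6-en-2-yn-1-ol
Product: 17 (2Z,6E)-8-[(tert-butyldimethylsilyl)oxy]-6-methyl-2-[(trimethylsilyl)methyl]octa-2,6-dien-1-ol, via alkenylmagnesium chelate 16 (not isolated)
Conditions: Me3SiCH2MgCl (3.5 equiv), CuI (10 mol%), THF, 0 °C → rt; aq NH4Cl
Reagents that add atoms: (trimethylsilyl)methylmagnesium chloride C[Si](C)(C)C[Mg]Cl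
Why: Copper-catalysed anti-carbomagnesiation of a propargylic alcohol: the magnesium alkoxide delivers Me3SiCH2 to C8 and magnesium to C9 in a five-membered chelate, so after protonation CH2SiMe3 (C17) is cis to the C11 chain and CH2OH (C7) is trans to it, the geometry the key step needs.

Step 11
Reactants: 17 allylsilane alcohol
Product: 18 (2E,6E)-1-bromo-8-[(tert-butyldimethylsilyl)oxy]-6-methyl-2-[(trimethylsilyl)methyl]octa-2,6-diene
Conditions: CBr4, PPh3, CH2Cl2, −20 °C
Reagents that add atoms: carbon tetrabromide BrC(Br)(Br)Br
Why: Appel bromination converts the primary allylic alcohol into the bromide under neutral conditions that should neither protodesilylate the allylsilane nor move the double bond.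

Step 12
Reactants: 8 bridged lactone sulfone; 18 allylic bromide
Product: 20 alkylated sulfone (C6 epimers), via lithiated sulfone 19 (not isolated)
Conditions: LDA, THF–DMPU, −78 °C; then 18, −78 → −30 °C
Reagents that add atoms: none
Why: Julia-type alkylation of the α-sulfonyl carbanion with the allylic bromide should form C6–C7 by SN2 at the CH2Br carbon, the lactone has no α-hydrogen, and the new C6 centre does not matter because the sulfone is removed next.

Step 13
Reactants: 20 alkylated sulfone
Product: 21 lactone allylsilane (19,10-olide with the complete C6–C15 chain)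
Conditions: SmI2, HMPA, THF, −20 °C; MeOH
Reagents that add atoms: none
Why: Reductive desulfonylation with SmI2/HMPA should cleave the C6–S bond cleanly, because the sulfone is neither allylic nor β to a leaving group, and leaves lactone, allylsilane, alkene and silyl ether alone.

Step 14
Reactants: 21 lactone allylsilane
Product: 23 15-O-TBS-isocupressic acid, via trimethylsilyl ester 22 (not isolated)
Conditions: TMSOTf (0.2 equiv), 2,6-di-tert-butyl-4-methylpyridine (0.3 equiv), CH2Cl2, −40 → 0 °C; aq citric acid/THF
Reagents that add atoms: none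
Why: Proposed new method: TMSOTf silylates the lactone carbonyl and the strained tertiary C10–O bond ionises, as in the known TMSOTf cleavage of tert-butyl esters, to a silyl ester and a C10 cation that is captured by the tethered allylsilane; the closest known reaction types are the Lewis acid-mediated tert-alkylation of allylsilanes by tertiary halides (Hosomi–Sakurai type), allylsilane-terminated cation–olefin cyclisation and Friedel–Crafts alkylation with tertiary γ-lactones. Ring B closes in a 6-endo-trig mode (C9 of the C8=C9 bond attacks C10) through a chair transition state, and the β-silyl cation at C8 gives up Me3Si+ to triflate, which forms only the C8=C17 exocyclic alkene and regenerates TMSOTf, so the step is a catalytic silyl-transfer cycloisomerisation. C10 is controlled by the bridged lactone, which holds the leaving oxygen axial on the β-face so that C9 bonds from the α-face with inversion and the C20 methyl moves into the β-axial position, giving the trans ring fusion. C9 is controlled by the alkene geometry set in step 10 (C7 trans to C11), which in the chair places the side chain equatorial (β) and H9 α. The step needs C–C bond formation to outrun proton loss from the cation and protodesilylation: the six-membered intramolecular capture, the rigid chair of ring A with C6 equatorial, and the hindered pyridine that removes traces of triflic acid should secure this, and the C13=C14 alkene is too far from C10 to compete.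

Step 15
Reactants: 23 15-O-TBS-isocupressic acid
Product: 24 isocupressic acid
Conditions: TBAF, THF, 0 °C → rt; aq NH4Cl
Reagents that add atoms: none
Why: Fluoride-mediated desilylation cleaves the primary TBS ether, and the carboxylic acid and both alkenes are inert to TBAF.

Step 16
Reactants: 24 isocupressic acid
Product: 25 15-acetoxyisocupressic acid
Conditions: Ac2O, pyridine, DMAP (cat.), CH2Cl2, 0 °C; aq NaHCO3/THF, then acidify
Reagents that add atoms: acetic anhydride CC(=O)OC(C)=O
Why: Pyridine/DMAP acetylation esterifies the primary allylic alcohol, while the hindered axial C19 acid can give at most a mixed anhydride that water cleaves again on work-up, so the free acid is kept.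

**Compound list**

1 | methyl 3-oxocyclohex-1-ene-1-carboxylate | COC(=O)C1=CC(=O)CCC1 | starting material
2 | methylzinc enolate (C5=C10, O–ZnMe) of methyl (S)-1-methyl-3-oxocyclohexane-1-carboxylate, not isolated | C[Zn]OC1CCC[C@](C=1)(C)C(=O)OC | intermediate
3 | methyl (1S)-2-(hydroxymethyl)-1-methyl-3-oxocyclohexane-1-carboxylate (both C5 epimers), not isolated | OCC1C(=O)CCC[C@]1(C)C(=O)OC | intermediate
4 | keto-lactone, (3aR,7aS)-7a-methylhexahydro-2-benzofuran-1,4-dione: cis-fused 19,6-olide, C6 and C19 β, C18 and H5 α, C10 ketone | O1C[C@@H]2C(=O)CCC[C@]2(C)C1=O | intermediate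
5 | methylene lactone: the same cis-fused 19,6-olide with C10=C20H2 | O1C[C@@H]2C(=C)CCC[C@]2(C)C1=O | intermediate
6 | thioether acid, (1S,2R)-1-methyl-3-methylidene-2-[(phenylsulfanyl)methyl]cyclohexane-1-carboxylic acid | c1ccccc1SC[C@@H]2C(=C)CCC[C@]2(C)C(=O)O | intermediate
7 | bridged lactone sulfide, 1,5-dimethyl-8-[(phenylsulfanyl)methyl]-6-oxabicyclo[3.2.1]octan-7-one: 19,10-olide, C19–O–C10 bridge β, C20 equatorial, C6 β cis to C19, H5 α | c1ccccc1SC[C@@H]2[C@@]3(C)CCC[C@]2(C)C(=O)O3 | intermediate
8 | bridged lactone sulfone: the same 19,10-olide with C6–SO2Ph | O=S(=O)(c1ccccc1)C[C@@H]2[C@@]3(C)CCC[C@]2(C)C(=O)O3 | intermediate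
9 | geranyl acetate, (2E)-3,7-dimethylocta-2,6-dien-1-yl acetate | CC(C)=CCC/C(C)=C/COC(C)=O | starting material
10 | secondary ozonide (1,2,4-trioxolane) of the 6,7-alkene of 9, not isolated | CC1(C)OOC(CC/C(C)=C/COC(C)=O)O1 | intermediate
11 | (E)-6-acetoxy-4-methylhex-4-enal | O=CCC/C(C)=C/COC(C)=O | intermediate
12 | (E)-3-methylhept-2-en-6-yn-1-ol | C#CCC/C(C)=C/CO | intermediate
13 | tert-butyldimethylsilyl ether of 12 | C#CCC/C(C)=C/CO[Si](C)(C)C(C)(C)C | intermediate
14 | lithium acetylide of 13, not isolated | [Li]C#CCC/C(C)=C/CO[Si](C)(C)C(C)(C)C | intermediate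
15 | (E)-8-[(tert-butyldimethylsilyl)oxy]-6-methyloct-6-en-2-yn-1-ol | OCC#CCC/C(C)=C/CO[Si](C)(C)C(C)(C)C | intermediate
16 | cyclic alkenylmagnesium alkoxide (2,5-dihydro-1,2-oxamagnesole, Mg on C9, CH2SiMe3 on C8), not isolated | C[Si](C)(C)CC1=C(CC/C(C)=C/CO[Si](C)(C)C(C)(C)C)[Mg]OC1 | intermediate
17 | (2Z,6E)-8-[(tert-butyldimethylsilyl)oxy]-6-methyl-2-[(trimethylsilyl)methyl]octa-2,6-dien-1-ol (CH2SiMe3 cis to the chain) | OC/C(C[Si](C)(C)C)=C/CC/C(C)=C/CO[Si](C)(C)C(C)(C)C | intermediate
18 | (2E,6E)-1-bromo-8-[(tert-butyldimethylsilyl)oxy]-6-methyl-2-[(trimethylsilyl)methyl]octa-2,6-diene (same geometry as 17) | BrC/C(C[Si](C)(C)C)=C/CC/C(C)=C/CO[Si](C)(C)C(C)(C)C | intermediate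
19 | C6-lithiated sulfone of 8, not isolated | O=S(=O)(c1ccccc1)C([Li])[C@@H]2[C@@]3(C)CCC[C@]2(C)C(=O)O3 | intermediate
20 | alkylated sulfone (C6 epimers): 19,10-olide with C6(SO2Ph)–C7H2–C8(CH2SiMe3)=C9H–C11 to C15–OTBS | O=S(=O)(c1ccccc1)C(C/C(C[Si](C)(C)C)=C/CC/C(C)=C/CO[Si](C)(C)C(C)(C)C)[C@@H]2[C@@]3(C)CCC[C@]2(C)C(=O)O3 | intermediate
21 | lactone allylsilane: 19,10-olide with the C6–C15 chain, (8Z)-C8(CH2SiMe3)=C9, (13E), 15-OTBS | C(C/C(C[Si](C)(C)C)=C/CC/C(C)=C/CO[Si](C)(C)C(C)(C)C)[C@@H]1[C@@]2(C)CCC[C@]1(C)C(=O)O2 | intermediate
22 | trimethylsilyl ester of 23, not isolated | C=C1CC[C@@H]2[C@](C)(CCC[C@]2(C)C(=O)O[Si](C)(C)C)[C@H]1CC/C(C)=C/CO[Si](C)(C)C(C)(C)C | intermediate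
23 | 15-O-TBS-isocupressic acid, (4S,5R,9S,10R,13E)-15-[(tert-butyldimethylsilyl)oxy]labda-8(17),13-dien-19-oic acid | C=C1CC[C@@H]2[C@](C)(CCC[C@]2(C)C(=O)O)[C@H]1CC/C(C)=C/CO[Si](C)(C)C(C)(C)C | intermediate
24 | isocupressic acid, (4S,5R,9S,10R,13E)-15-hydroxylabda-8(17),13-dien-19-oic acid | C=C1CC[C@@H]2[C@](C)(CCC[C@]2(C)C(=O)O)[C@H]1CC/C(C)=C/CO | intermediate
25 | 15-acetoxyisocupressic acid, (4S,5R,9S,10R,13E)-15-acetoxylabda-8(17),13-dien-19-oic acid | C=C1CC[C@@H]2[C@](C)(CCC[C@]2(C)C(=O)O)[C@H]1CC/C(C)=C/COC(C)=O | target

**Step count and risks**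

Total step count: 16. Longest linear sequence: 11 steps (9 → 25, steps 6–16); the ring-A branch (1 → 25, steps 1–5 and 12–16) has 10.

Steps most likely to fail:

1. Step 14 (Proposed new method). The C10 cation may lose a proton to C1 or C5 faster than it is captured, which gives ring-A alkenes that cannot re-ionise under aprotic conditions. The allylsilane may be protodesilylated by adventitious triflic acid, ionisation with catalytic TMSOTf may stall, or the ion pair may relax and leak to the cis-fused decalin. The fallback uses known chemistry, sets out from 21 and returns at 23. Lactone 21 would be reduced with LiAlH4 (THF, 0 °C) to the 10,19-diol F1, and the primary C19 hydroxyl acetylated (Ac2O, pyridine, 0 °C) to give monoacetate F2. The free tertiary C10 alcohol would then be ionised with BF3·OEt2 (CH2Cl2, −78 °C), the established generation of a tertiary cation from a tertiary alcohol with allylsilane termination, to give the bicyclic 19-acetate F3. Methanolysis (K2CO3, MeOH) would give the 19-alcohol F4, Dess–Martin oxidation the 19-aldehyde F5, and Pinnick oxidation (NaClO2, NaH2PO4, 2-methyl-2-butene) the acid 23.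

2. Step 1. Capture of the zinc enolate by formaldehyde may be slow (oligomerisation of formaldehyde, proton transfer that scrambles the enolate regiochemistry). The hydroxymethyl ketone may undergo β-elimination to the α-methylene ketone during lactonisation, and the enantioselectivity of the conjugate addition may erode. The fallback sets out from 1 and returns at 4. The same conjugate addition would be run, but the enolate trapped with TMSCl/Et3N and isolated as the silyl enol ether F6. This would be hydroxymethylated with aqueous formaldehyde and a lanthanide triflate catalyst (Yb(OTf)3, THF/H2O, Mukaiyama aldol in water) to hydroxymethyl ketone 3, which would be lactonised with TsOH to 4.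

3. Step 3. SN2 attack at the β-branched C6 may be slow, E2 loss of the carboxylate to a conjugated diene may compete, and reversible attack at the carbonyl may consume thiolate. The fallback sets out from 4, returns at 7 and bypasses steps 2–4. MeCeCl2 (MeLi, CeCl3, THF, −78 °C) would be added to the C10 ketone of 4. Attack from the α-face, anti to the axial C19 acyl group, should give the β-alkoxide, which attacks C19 and expels the more stable primary C6 alkoxide (translactonisation) to give the 19,10-lactone alcohol F7. Its C6 hydroxyl would be converted into the phenyl sulfide with PhSSPh/Bu3P (THF, 60 °C) to give 7.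

Further compounds
F1 | step 14 | 10,19-diol from reduction of 21 (C10–OH β, C19H2OH, allylsilane and OTBS kept) | C(C/C(C[Si](C)(C)C)=C/CC/C(C)=C/CO[Si](C)(C)C(C)(C)C)[C@@H]1[C@](C)(O)CCC[C@]1(C)CO
F2 | step 14 | 19-monoacetate of F1 | C(C/C(C[Si](C)(C)C)=C/CC/C(C)=C/CO[Si](C)(C)C(C)(C)C)[C@@H]1[C@](C)(O)CCC[C@]1(C)COC(C)=O
F3 | step 14 | (13E)-19-acetoxy-15-[(tert-butyldimethylsilyl)oxy]labda-8(17),13-diene | C=C1CC[C@@H]2[C@](C)(CCC[C@]2(C)COC(C)=O)[C@H]1CC/C(C)=C/CO[Si](C)(C)C(C)(C)C
F4 | step 14 | (13E)-15-[(tert-butyldimethylsilyl)oxy]labda-8(17),13-dien-19-ol | C=C1CC[C@@H]2[C@](C)(CCC[C@]2(C)CO)[C@H]1CC/C(C)=C/CO[Si](C)(C)C(C)(C)C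
F5 | step 14 | (13E)-15-[(tert-butyldimethylsilyl)oxy]labda-8(17),13-dien-19-al | C=C1CC[C@@H]2[C@](C)(CCC[C@]2(C)C=O)[C@H]1CC/C(C)=C/CO[Si](C)(C)C(C)(C)C
F6 | step 1 | methyl (S)-1-methyl-3-[(trimethylsilyl)oxy]cyclohex-2-ene-1-carboxylate (C5=C10 silyl enol ether) | C[Si](C)(C)OC1CCC[C@](C=1)(C)C(=O)OC
F7 | step 3 | 19,10-lactone alcohol, 8-(hydroxymethyl)-1,5-dimethyl-6-oxabicyclo[3.2.1]octan-7-one (C6–OH cis to C19) | OC[C@@H]1[C@@]2(C)CCC[C@]1(C)C(=O)O2
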